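**Retrosynthetic overview**

- The route rests on ring carbon C1 of the benzene ring of target 12: it carries the ester carbon C7 (whose oxygen holds the C21 chain) and sits between C2–OH and C6–H, with C3–OH next to C2. C1 is therefore treated as a carbon inserted between a ketone carbon (future C2) and its saturated neighbour (future C6) in a five-membered ring that already holds both oxygens.
- 12 ⇐ 11 by removal of the C3 benzyl ether; 11 ⇐ 10 by loss of H2 across C5–C6 (aromatization).
- 10 ⇐ 3 + 8 by one-carbon ring enlargement: the diazo carbon of 8 becomes C1 and the bonds C1–C2 and C1–C6 are formed. This is the only ring-forming event; the five-membered ring of 3 grows to the six-membered carbocycle, which is aromatized afterwards.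
- 3 ⇐ 1 + 2 (O-benzylation of the enol); 8 ⇐ 6 ⇐ 4 + 5 (acylation, then conversion of the bromoacetate to the diazoacetate).

Key step: step 4

Remark: cyclopentane-1,2-dione 1 is taken to react as its enol tautomer, 2-hydroxycyclopent-2-en-1-one, the form present in solution. Ring atoms are numbered as in the target throughout (C1 ester-bearing, C2 and C3 oxygenated, C4–C6 CH).

**Route**

Step 1
Reactants: 1 cyclopentane-1,2-dione; 2 benzyl bromide
Product: 3 2-(benzyloxy)cyclopent-2-en-1-one
Conditions: K2CO3, DMF, 0 °C → rt
Reagents that add atoms: none
Why: Williamson-type O-alkylation of the acidic enol (diosphenol) of a symmetric 1,2-dione, whose potassium enolate in a dipolar aprotic solvent should react mainly at oxygen, and only one enol ether is possible.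

Step 2
Reactants: 4 heneicosan-1-ol; 5 bromoacetyl bromide
Product: 6 heneicosyl 2-bromoacetate
Conditions: pyridine, CH2Cl2, 0 °C → rt
Reagents that add atoms: none
Why: Acylation of a primary alcohol by an acyl bromide (esterification), which is much faster than displacement of the alkyl bromide, so the CH2Br group should be kept for the next step.

Step 3
Reactants: 6 heneicosyl 2-bromoacetate
Product: 8 heneicosyl 2-diazoacetate, via alkylated ditosylhydrazide 7 (not isolated)
Conditions: TsNHNHTs (2 equiv), DBU (5 equiv), THF, 0 °C
Reagents that add atoms: N,N'-ditosylhydrazine, Cc1ccc(cc1)S(=O)(=O)NNS(=O)(=O)c1ccc(C)cc1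
Why: Fukuyama diazoacetate synthesis, in which the ditosylhydrazine anion displaces bromide (SN2) to give 7 and DBU then induces two successive eliminations of p-toluenesulfinate to leave the diazo group, under conditions that do not touch the ester.

Step 4
Reactants: 3 2-(benzyloxy)cyclopent-2-en-1-one; 8 heneicosyl 2-diazoacetate
Product: 10 heneicosyl 3-(benzyloxy)-2-oxocyclohex-3-ene-1-carboxylate, via diazonium alkoxide BF3 adduct 9 (not isolated)
Conditions: BF3·OEt2 (1.2 equiv), CH2Cl2, −20 °C → rt; 3 in slight excess, 8 added slowly
Reagents that add atoms: none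
Why: BF3 coordinates the carbonyl of 3, the diazo carbon of 8 adds to the carbonyl carbon (new bond C1–C2) to give the diazonium alkoxide 9, and the saturated ring CH2 antiperiplanar to the departing N2 shifts to the diazo carbon (new bond C1–C6), leaving the ring-enlarged β-keto ester 10. The closest known reaction is the Lewis-acid-promoted diazoacetate homologation of cyclic ketones, conjugated cycloalkenones included (Tiffeneau–Demjanov-type ring enlargement). The six-membered carbocycle is not closed end to end but arises by 1,2-alkyl shift from the five-membered ring, so no cyclization mode has to be met. The only new stereocentre, C1 of 10, forms racemic, is enolizable and later becomes an arene carbon, so it needs no control. The step needs migration of the sp3 CH2 rather than the benzyloxy-bearing vinyl carbon, and 1,2-addition rather than attack on the C=C; the first should follow from the poor migratory aptitude of an sp2 carbon that carries an inductively withdrawing oxygen and would lose enone conjugation on migrating, the second from BF3 activation of the C=O at low temperature and the electron-rich β-carbon of the enol ether. The enolized, BF3-chelated product is far less electrophilic than 3, so a second insertion should not compete.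

Step 5
Reactants: 10 heneicosyl 3-(benzyloxy)-2-oxocyclohex-3-ene-1-carboxylate
Product: 11 heneicosyl 3-(benzyloxy)-2-hydroxybenzoate
Conditions: DDQ (1.1 equiv), 1,4-dioxane, rt → 60 °C
Reagents that add atoms: none
Why: DDQ dehydrogenation (aromatization), in which the dienol tautomer of 10, a cyclohexa-1,3-diene with OH at C2 and OBn at C3, should transfer hydride from C5 to DDQ (cation stabilized by the C3 oxygen) and then lose the C6 proton to give the arene directly, while the plain benzyl ether and the saturated chain are inert to DDQ under anhydrous conditions.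

Step 6
Reactants: 11 heneicosyl 3-(benzyloxy)-2-hydroxybenzoate
Product: 12 heneicosyl 2,3-dihydroxybenzoate
Conditions: H2 (1 atm), 10% Pd/C, THF/EtOAc, rt
Reagents that add atoms: none
Why: Catalytic hydrogenolysis of an aryl benzyl ether over Pd/C, in which the alkyl ester C–O bond is not benzylic and the arene is not reduced at 1 atm, so only the benzyl group should be lost to give the catechol.

**Compound list**

1 | cyclopentane-1,2-dione | O=C1CCCC1=O | starting material
2 | benzyl bromide | BrCc1ccccc1 | starting material
3 | 2-(benzyloxy)cyclopent-2-en-1-one | O=C1CCC=C1OCc1ccccc1 | intermediate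
4 | heneicosan-1-ol | CCCCCCCCCCCCCCCCCCCCCO | starting material
5 | bromoacetyl bromide | BrCC(Br)=O | starting material
6 | heneicosyl 2-bromoacetate | CCCCCCCCCCCCCCCCCCCCCOC(=O)CBr | intermediate
7 | heneicosyl 2-[1,2-bis(4-methylbenzenesulfonyl)hydrazin-1-yl]acetate | CCCCCCCCCCCCCCCCCCCCCOC(=O)CN(NS(=O)(=O)c1ccc(C)cc1)S(=O)(=O)c1ccc(C)cc1 | intermediate (not isolated)
8 | heneicosyl 2-diazoacetate | CCCCCCCCCCCCCCCCCCCCCOC(=O)C=[N+]=[N-] | intermediate
9 | BF3 adduct of the diazonium alkoxide, 1-[2-(benzyloxy)-1-(trifluoroboranuidyloxy)cyclopent-2-en-1-yl]-2-(heneicosyloxy)-2-oxoethane-1-diazonium (mixture of diastereomers, both centres lost on rearrangement and enolization) | CCCCCCCCCCCCCCCCCCCCCOC(=O)C([N+]#N)C1(O[B-](F)(F)F)CCC=C1OCc1ccccc1 | intermediate (not isolated)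
10 | heneicosyl 3-(benzyloxy)-2-oxocyclohex-3-ene-1-carboxylate (racemic at C1, in equilibrium with its enol) | CCCCCCCCCCCCCCCCCCCCCOC(=O)C1CCC=C(OCc2ccccc2)C1=O | intermediate
11 | heneicosyl 3-(benzyloxy)-2-hydroxybenzoate | CCCCCCCCCCCCCCCCCCCCCOC(=O)c1cccc(OCc2ccccc2)c1O | intermediate
12 | heneicosyl 2,3-dihydroxybenzoate | CCCCCCCCCCCCCCCCCCCCCOC(=O)c1cccc(O)c1O | target

**Count**

Total steps: 6. Longest linear sequence: 5 steps (steps 2, 3, 4, 5, 6, from heneicosan-1-ol 4).

**Steps most likely to fail, with fallbacks**

1. Step 4 (ring enlargement). The diazoacetate may add too slowly to the deactivated conjugated carbonyl, the vinyl carbon may migrate in competition, or the Lewis acid may ionize the benzyl enol ether. The fallback reaches the same β-keto ester without a ring enlargement, by C-acylation of a six-membered enolate. It sets out from heneicosan-1-ol 4, which with 1,1'-carbonyldiimidazole (THF, rt) should give heneicosyl 1H-imidazole-1-carboxylate F1. In parallel, cyclohexane-1,2-dione is O-benzylated with benzyl bromide 2 (K2CO3, DMF) to 2-(benzyloxy)cyclohex-2-en-1-one F2. Kinetic deprotonation of F2 at its only saturated α-carbon with LiN(iPr)2 (THF, −78 °C) gives lithium 6-(benzyloxy)cyclohexa-1,5-dien-1-olate F3. F3 is C-acylated by F1 in the presence of BF3·OEt2 (a known enolate acylation with alkyl imidazole-1-carboxylates) and, after NH4Cl quench, should deliver 10, where the route is rejoined at step 5.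

2. Step 5 (aromatization). Hydride transfer to DDQ may be slow, or the oxidant may over-oxidize the electron-rich dienol and phenol or attack the benzylic position of the ether. The fallback sets out from 10 and uses selenoxide elimination. PhSeCl and pyridine (CH2Cl2, 0 °C) should selenenylate the β-keto ester at C1 to give heneicosyl 3-(benzyloxy)-2-oxo-1-(phenylselanyl)cyclohex-3-ene-1-carboxylate F4. Aqueous H2O2 (CH2Cl2, 0 °C → rt) oxidizes it to heneicosyl 3-(benzyloxy)-2-oxo-1-(phenylseleninyl)cyclohex-3-ene-1-carboxylate F5. F5 undergoes syn-elimination across C1–C6 to heneicosyl 5-(benzyloxy)-6-oxocyclohexa-1,4-diene-1-carboxylate F6, and this cross-conjugated dienone tautomerizes in the flask to 11, where the route is rejoined at step 6.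

3. Step 1 (O-benzylation). The ambident enolate may be benzylated at carbon (C3 of the dione), and the dione may self-condense under base. The fallback sets out from 1 and avoids the enolate altogether. Acid-catalysed enol etherification with benzyl alcohol (TsOH·H2O cat., toluene, reflux with azeotropic removal of water) proceeds through the hemiketal and dehydration and should give 3 directly, where the route is rejoined at step 4 (no new compound, F0).

**Further compounds**

F1 | step 4 | heneicosyl 1H-imidazole-1-carboxylate | CCCCCCCCCCCCCCCCCCCCCOC(=O)n1ccnc1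
F2 | step 4 | 2-(benzyloxy)cyclohex-2-en-1-one | O=C1CCCC=C1OCc1ccccc1
F3 | step 4 | lithium 6-(benzyloxy)cyclohexa-1,5-dien-1-olate | [Li+].[O-]C1=CCCC=C1OCc1ccccc1
F4 | step 5 | heneicosyl 3-(benzyloxy)-2-oxo-1-(phenylselanyl)cyclohex-3-ene-1-carboxylate | CCCCCCCCCCCCCCCCCCCCCOC(=O)C1([Se]c2ccccc2)CCC=C(OCc2ccccc2)C1=O
F5 | step 5 | heneicosyl 3-(benzyloxy)-2-oxo-1-(phenylseleninyl)cyclohex-3-ene-1-carboxylate | CCCCCCCCCCCCCCCCCCCCCOC(=O)C1([Se](=O)c2ccccc2)CCC=C(OCc2ccccc2)C1=O
F6 | step 5 | heneicosyl 5-(benzyloxy)-6-oxocyclohexa-1,4-diene-1-carboxylate | CCCCCCCCCCCCCCCCCCCCCOC(=O)C1=CCC=C(OCc2ccccc2)C1=O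
F0 | step 1 | none | none
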